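**Retrosynthetic overview**
1. Pyran last: O–C15/C14–Cl by chloronium-induced cyclisation of tertiary alcohol 20; C11–C12 by Felkin-controlled addition of a homoprenyl nucleophile to the C7 methyl ketone 17.
2. C10: methyl added to the convex face of the N-sulfinyl ketimine of cis-decalone 13, then N-formylation.
3. Ring B (key step): C7–C8 by 6-endo cyclisation of a C7 radical, released by deoxygenation of a carbinol, onto a vinyl ketone (11 → 13).
4. Ring A: alkoxide-templated Diels–Alder reaction of (R)-dienol 7 with divinyl ketone; the carbinol stereocentre sets C1/C6 and is then erased in the radical step.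
5. Dienol 7 from methyl pyruvate and 2-methylbut-1-en-3-yne. Ring order: ring A, ring B, pyran.

Assumption: kalihinene numbering is used (C1/C6 ring fusion, C4=C5, C7 bears the pyran, C10 bears N, C11–C15 pyran carbons); the target SMILES reads as 1S,6R,7R,10R,11R,14S. The route is a design on paper; the stereochemical outcomes are predictions from the models named in each step.

**Step 1**
Reactants: 1 methyl 2-oxopropanoate
Product: 2 methyl 2-methyl-1,3-dioxolane-2-carboxylate
Conditions: HOCH2CH2OH, p-TsOH (cat.), toluene, reflux, Dean–Stark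
Reagents that add atoms: ethylene glycol, OCCO
Why: Acid-catalysed ketalisation protects the ketone that later becomes the C11 carbonyl, and no stereocentre is formed.

**Step 2**
Reactants: 3 2-methylbut-1-en-3-yne; 2 methyl 2-methyl-1,3-dioxolane-2-carboxylate
Product: 5 4-methyl-1-(2-methyl-1,3-dioxolan-2-yl)pent-4-en-2-yn-1-one, via lithium acetylide 4 (not isolated)
Conditions: n-BuLi, THF, −78 °C; then 2, −78 °C; aq. NH4Cl at −78 °C
Reagents that add atoms: none
Why: Acylation of a lithium acetylide by an α,α-dialkoxy ester stops at the ynone because the chelated tetrahedral intermediate survives until the cold quench, and no stereocentre is formed.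

**Step 3**
Reactants: 5 4-methyl-1-(2-methyl-1,3-dioxolan-2-yl)pent-4-en-2-yn-1-one
Product: 6 (1R)-4-methyl-1-(2-methyl-1,3-dioxolan-2-yl)pent-4-en-2-yn-1-ol
Conditions: (S)-2-methyl-CBS-oxazaborolidine (10 mol%), catecholborane, toluene, −78 °C
Reagents that add atoms: none
Why: Corey–Bakshi–Shibata reduction with the tertiary dioxolanyl carbon as the large group and the alkynyl as the small group gives the (R)-carbinol, which is the temporary control element for C6/C1.

**Step 4**
Reactants: 6 (1R)-4-methyl-1-(2-methyl-1,3-dioxolan-2-yl)pent-4-en-2-yn-1-ol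
Product: 7 (1R,2E)-4-methyl-1-(2-methyl-1,3-dioxolan-2-yl)penta-2,4-dien-1-ol
Conditions: NaAlH2(OCH2CH2OMe)2, THF, 0 °C to rt; Rochelle salt
Reagents that add atoms: none
Why: Hydroxyl-directed trans-hydroalumination of the propargylic alcohol gives the (E)-dienol without touching the carbinol stereocentre.

**Step 5**
Reactants: 8 penta-1,4-dien-3-ol
Product: 9 penta-1,4-dien-3-one
Conditions: activated MnO2, CH2Cl2, 0 °C to rt; filtered, solution used at once
Reagents that add atoms: none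
Why: Allylic alcohol oxidation gives the bis-vinyl ketone dienophile, and no stereocentre is involved.

**Step 6**
Reactants: 7 (1R,2E)-4-methyl-1-(2-methyl-1,3-dioxolan-2-yl)penta-2,4-dien-1-ol; 9 penta-1,4-dien-3-one
Product: 11 1-[(1S,2R)-2-[(R)-hydroxy(2-methyl-1,3-dioxolan-2-yl)methyl]-4-methylcyclohex-3-en-1-yl]prop-2-en-1-one, via magnesium alkoxide 10 (not isolated)
Conditions: MeMgBr (1.0 equiv), CH2Cl2, 0 °C; then 9 (3 equiv), −20 °C to rt; aq. NH4Cl
Reagents that add atoms: none
Why: Alkoxide-templated Diels–Alder reaction in which the magnesium alkoxide binds the enone carbonyl, so the dienophile adds ortho/para and endo on the oxygen-bearing face of the diene with H7 eclipsing the diene and the bulky dioxolanyl group anti, which for the (R)-carbinol sets C6 as R and C1 as S (cis).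

**Step 7 (key step)**
Reactants: 11 1-[(1S,2R)-2-[(R)-hydroxy(2-methyl-1,3-dioxolan-2-yl)methyl]-4-methylcyclohex-3-en-1-yl]prop-2-en-1-one
Product: 13 (4R,4aR,8aS)-6-methyl-4-(2-methyl-1,3-dioxolan-2-yl)-3,4,4a,7,8,8a-hexahydronaphthalen-1(2H)-one, via benzoxazoline aminal 12 (not isolated)
Conditions: 5,7-di-tert-butyl-3-phenylbenzoxazolium BF4, pyridine, MTBE, rt; then [Ir(ppy)2(dtbbpy)]PF6 (1 mol%), NaOAc, MTBE/DMSO (0.01 M), 450 nm LEDs, rt
Reagents that add atoms: none
Why: Photoredox deoxygenative radical generation (oxidation of the aminal, β-scission of the C7–O bond) followed by 6-endo-trig Giese cyclisation of the nucleophilic C7 radical onto the terminal carbon of the vinyl ketone forms C7–C8 and closes ring B as the cis-decalone, the carbinol stereocentre being erased and C7 re-formed with the dioxolanyl group equatorial in a chair-like transition state that keeps the C1 acyl group equatorial on ring A.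

**Step 8**
Reactants: 13 (4R,4aR,8aS)-6-methyl-4-(2-methyl-1,3-dioxolan-2-yl)-3,4,4a,7,8,8a-hexahydronaphthalen-1(2H)-one
Product: 14 (R)-N-[(1E,4R,4aR,8aS)-6-methyl-4-(2-methyl-1,3-dioxolan-2-yl)-3,4,4a,7,8,8a-hexahydronaphthalen-1(2H)-ylidene]-2-methylpropane-2-sulfinamide
Conditions: (R)-t-BuS(O)NH2, Ti(OEt)4, THF, 45 °C
Reagents that add atoms: (R)-2-methylpropane-2-sulfinamide, CC(C)(C)[S@@](=O)N
Why: Ellman condensation gives the (E)-N-sulfinyl ketimine with sulfur anti to the branched C1, under mild conditions chosen to avoid epimerising the ring-fusion carbon, and no new carbon stereocentre is formed.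

**Step 9**
Reactants: 14 (R)-N-[(1E,4R,4aR,8aS)-6-methyl-4-(2-methyl-1,3-dioxolan-2-yl)-3,4,4a,7,8,8a-hexahydronaphthalen-1(2H)-ylidene]-2-methylpropane-2-sulfinamide
Product: 15 (R)-N-[(1R,4R,4aR,8aS)-1,6-dimethyl-4-(2-methyl-1,3-dioxolan-2-yl)-1,2,3,4,4a,7,8,8a-octahydronaphthalen-1-yl]-2-methylpropane-2-sulfinamide
Conditions: AlMe3, toluene, −78 °C; then MeLi, −78 °C; aq. NH4Cl
Reagents that add atoms: methyllithium, [Li]C; trimethylaluminium, C[Al](C)C (the methyl is transferred from the ate complex of the two)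
Why: Ellman 1,2-addition through the six-membered chelated chair delivers methyl to the convex face of the cis-decalin, the (R)-sulfur being matched to that face, which sets C10 as R with nitrogen equatorial and methyl axial.

**Step 10**
Reactants: 15 (R)-N-[(1R,4R,4aR,8aS)-1,6-dimethyl-4-(2-methyl-1,3-dioxolan-2-yl)-1,2,3,4,4a,7,8,8a-octahydronaphthalen-1-yl]-2-methylpropane-2-sulfinamide
Product: 17 N-[(1R,4R,4aR,8aS)-4-acetyl-1,6-dimethyl-1,2,3,4,4a,7,8,8a-octahydronaphthalen-1-yl]formamide, via ammonium chloride 16 (not isolated)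
Conditions: 2 M aq. HCl, THF, rt; evaporate; HCO2Ac, Et3N, CH2Cl2, 0 °C to rt; then DBU (cat.), rt
Reagents that add atoms: water, O; acetic formic anhydride, O=COC(C)=O
Why: Acid cleaves the N–S bond and the dioxolane, the mixed anhydride N-formylates the hindered amine, and base equilibration of the now enolisable C7 favours the equatorial acetyl epimer that avoids a 1,3-diaxial N/C5 contact (an estimated preference of about 1 kcal/mol, the target configuration).

**Step 11**
Reactants: 18 5-bromo-2-methylpent-2-ene; 17 N-[(1R,4R,4aR,8aS)-4-acetyl-1,6-dimethyl-1,2,3,4,4a,7,8,8a-octahydronaphthalen-1-yl]formamide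
Product: 20 N-[(1R,4R,4aR,8aS)-4-[(2R)-2-hydroxy-6-methylhept-5-en-2-yl]-1,6-dimethyl-1,2,3,4,4a,7,8,8a-octahydronaphthalen-1-yl]formamide, via Grignard reagent 19 (not isolated)
Conditions: Mg, THF; anhydrous CeCl3, THF, −78 °C; then 17, −78 to 0 °C (3 equiv of 19); aq. NH4Cl
Reagents that add atoms: none
Why: Organocerium 1,2-addition to the methyl ketone under Felkin–Anh control (C6 as the large group anti to the nucleophile, attack past H7) sets C11 as R, while the formamide is protected as its amidate by the first equivalent.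

**Step 12**
Reactants: 20 N-[(1R,4R,4aR,8aS)-4-[(2R)-2-hydroxy-6-methylhept-5-en-2-yl]-1,6-dimethyl-1,2,3,4,4a,7,8,8a-octahydronaphthalen-1-yl]formamide
Product: 21 N-[(1R,4R,4aR,8aS)-4-[(2R,5S)-5-chloro-2,6,6-trimethyloxan-2-yl]-1,6-dimethyl-1,2,3,4,4a,7,8,8a-octahydronaphthalen-1-yl]formamide
Conditions: Et2SCl·SbCl6 (1.05 equiv), 2,6-di-tert-butyl-4-methylpyridine, MeNO2/CH2Cl2, −40 °C
Reagents that add atoms: chlorodiethylsulfonium hexachloroantimonate, CC[S+](Cl)CC.Cl[Sb-](Cl)(Cl)(Cl)(Cl)Cl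
Why: Chloronium-induced 6-endo (Markovnikov) chloroetherification through a chair transition state with chlorine and the decalinyl group equatorial and the C11 methyl axial sets C14 as S, the exposed side-chain alkene being expected to react before the hindered ring alkene.

**Compound list**
1 | methyl 2-oxopropanoate (methyl pyruvate) | CC(=O)C(=O)OC | starting material
2 | methyl 2-methyl-1,3-dioxolane-2-carboxylate | COC(=O)C1(C)OCCO1 | intermediate
3 | 2-methylbut-1-en-3-yne | C=C(C)C#C | starting material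
4 | (3-methylbut-3-en-1-yn-1-yl)lithium | [Li]C#CC(C)=C | intermediate
5 | 4-methyl-1-(2-methyl-1,3-dioxolan-2-yl)pent-4-en-2-yn-1-one | C=C(C)C#CC(=O)C1(C)OCCO1 | intermediate
6 | (1R)-4-methyl-1-(2-methyl-1,3-dioxolan-2-yl)pent-4-en-2-yn-1-ol | C=C(C)C#C[C@@H](O)C1(C)OCCO1 | intermediate
7 | (1R,2E)-4-methyl-1-(2-methyl-1,3-dioxolan-2-yl)penta-2,4-dien-1-ol | C=C(C)/C=C/[C@@H](O)C1(C)OCCO1 | intermediate
8 | penta-1,4-dien-3-ol | C=CC(O)C=C | starting material
9 | penta-1,4-dien-3-one | C=CC(=O)C=C | intermediate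
10 | bromomagnesium alkoxide of 7 | C=C(C)/C=C/[C@@H](O[Mg]Br)C1(C)OCCO1 | intermediate
11 | 1-[(1S,2R)-2-[(R)-hydroxy(2-methyl-1,3-dioxolan-2-yl)methyl]-4-methylcyclohex-3-en-1-yl]prop-2-en-1-one | CC1=C[C@@H]([C@@H](O)C2(C)OCCO2)[C@@H](C(=O)C=C)CC1 | intermediate
12 | O-(5,7-di-tert-butyl-3-phenyl-2,3-dihydro-1,3-benzoxazol-2-yl) ether of 11 (aminal carbon unassigned) | CC1=C[C@@H]([C@@H](OC2Oc3c(C(C)(C)C)cc(C(C)(C)C)cc3N2c2ccccc2)C2(C)OCCO2)[C@@H](C(=O)C=C)CC1 | intermediate
13 | (4R,4aR,8aS)-6-methyl-4-(2-methyl-1,3-dioxolan-2-yl)-3,4,4a,7,8,8a-hexahydronaphthalen-1(2H)-one | CC1=C[C@H]2[C@H](C3(C)OCCO3)CCC(=O)[C@H]2CC1 | intermediate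
14 | (R)-N-[(1E,4R,4aR,8aS)-6-methyl-4-(2-methyl-1,3-dioxolan-2-yl)-3,4,4a,7,8,8a-hexahydronaphthalen-1(2H)-ylidene]-2-methylpropane-2-sulfinamide | CC1=C[C@H]2[C@H](C3(C)OCCO3)CC/C(=N\[S@](=O)C(C)(C)C)[C@H]2CC1 | intermediate
15 | (R)-N-[(1R,4R,4aR,8aS)-1,6-dimethyl-4-(2-methyl-1,3-dioxolan-2-yl)-1,2,3,4,4a,7,8,8a-octahydronaphthalen-1-yl]-2-methylpropane-2-sulfinamide | CC1=C[C@H]2[C@H](C3(C)OCCO3)CC[C@@](C)(N[S@](=O)C(C)(C)C)[C@H]2CC1 | intermediate
16 | (1R,4R,4aR,8aS)-4-acetyl-1,6-dimethyl-1,2,3,4,4a,7,8,8a-octahydronaphthalen-1-aminium chloride | CC1=C[C@H]2[C@H](C(C)=O)CC[C@@](C)([NH3+])[C@H]2CC1.[Cl-] | intermediate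
17 | N-[(1R,4R,4aR,8aS)-4-acetyl-1,6-dimethyl-1,2,3,4,4a,7,8,8a-octahydronaphthalen-1-yl]formamide | CC1=C[C@H]2[C@H](C(C)=O)CC[C@@](C)(NC=O)[C@H]2CC1 | intermediate
18 | 5-bromo-2-methylpent-2-ene | CC(C)=CCCBr | starting material
19 | (4-methylpent-3-en-1-yl)magnesium bromide | CC(C)=CCC[Mg]Br | intermediate
20 | N-[(1R,4R,4aR,8aS)-4-[(2R)-2-hydroxy-6-methylhept-5-en-2-yl]-1,6-dimethyl-1,2,3,4,4a,7,8,8a-octahydronaphthalen-1-yl]formamide | CC1=C[C@H]2[C@H]([C@](C)(O)CCC=C(C)C)CC[C@@](C)(NC=O)[C@H]2CC1 | intermediate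
21 | N-[(1R,4R,4aR,8aS)-4-[(2R,5S)-5-chloro-2,6,6-trimethyloxan-2-yl]-1,6-dimethyl-1,2,3,4,4a,7,8,8a-octahydronaphthalen-1-yl]formamide | CC1=C[C@H]2[C@H]([C@@]3(C)CC[C@H](Cl)C(C)(C)O3)CC[C@@](C)(NC=O)[C@H]2CC1 | target

**Step count**
Total: 12 steps. Longest linear sequence: 11 steps (1–4, 6–12); step 5 is a one-step side branch.

**The three steps most likely to fail**

Step 6 (templated Diels–Alder). Divinyl ketone can polymerise or take up the alkoxide by oxa-Michael addition, and the facial control rests on a model. The fallback tethers the dienophile covalently and sets out from 7. Acylation with acryloyl chloride (Et3N, CH2Cl2, −20 °C) gives (1R,2E)-4-methyl-1-(2-methyl-1,3-dioxolan-2-yl)penta-2,4-dien-1-yl prop-2-enoate F1. Intramolecular Diels–Alder reaction (toluene, BHT, 170 °C) delivers the dienophile on the oxygen face and gives the cis-fused lactone (3R,3aR,7aS)-5-methyl-3-(2-methyl-1,3-dioxolan-2-yl)-3a,6,7,7a-tetrahydro-2-benzofuran-1(3H)-one F2; any trans-fused isomer is separated. Opening with MeNH(OMe)·HCl and i-PrMgCl gives (1S,2R)-2-[(R)-hydroxy(2-methyl-1,3-dioxolan-2-yl)methyl]-N-methoxy-N,4-dimethylcyclohex-3-ene-1-carboxamide F3, and vinylmagnesium bromide converts this to 11, where the route is rejoined.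

Step 7 (deoxygenative radical cyclisation). The neopentyl-type secondary alcohol may condense poorly with the benzoxazolium salt, and the vinyl ketone is sensitive to the reagents.

Step 12 (chloroetherification). The chloronium source may attack the ring alkene or the formamide, 5-exo closure may compete, and the C14 selectivity is substrate-controlled. The fallback sets C14 by reagent control without a free chloronium donor and sets out from 20. Epoxidation with the L-fructose-derived Shi ketone (Oxone, buffered MeCN/H2O) gives N-[(1R,4R,4aR,8aS)-4-[(2R)-4-[(2S)-3,3-dimethyloxiran-2-yl]-2-hydroxybutan-2-yl]-1,6-dimethyl-1,2,3,4,4a,7,8,8a-octahydronaphthalen-1-yl]formamide F4. Camphorsulfonic acid induces 5-exo opening with inversion at C14 to give the oxolane carbinol N-[(1R,4R,4aR,8aS)-4-[(2R,5R)-5-(2-hydroxypropan-2-yl)-2-methyloxolan-2-yl]-1,6-dimethyl-1,2,3,4,4a,7,8,8a-octahydronaphthalen-1-yl]formamide F5. Ring-expanding chlorination (TMSCl, cat. ZnCl2, CH2Cl2) ionises the tertiary carbinol to a bicyclic oxonium ion that chloride opens at C14 with inversion, giving 21 directly.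

**Further compounds**
F1 | step 6 | (1R,2E)-4-methyl-1-(2-methyl-1,3-dioxolan-2-yl)penta-2,4-dien-1-yl prop-2-enoate | C=CC(=O)O[C@H](/C=C/C(C)=C)C1(C)OCCO1
F2 | step 6 | (3R,3aR,7aS)-5-methyl-3-(2-methyl-1,3-dioxolan-2-yl)-3a,6,7,7a-tetrahydro-2-benzofuran-1(3H)-one | CC1=C[C@H]2[C@H](C3(C)OCCO3)OC(=O)[C@H]2CC1
F3 | step 6 | (1S,2R)-2-[(R)-hydroxy(2-methyl-1,3-dioxolan-2-yl)methyl]-N-methoxy-N,4-dimethylcyclohex-3-ene-1-carboxamide | CC1=C[C@@H]([C@@H](O)C2(C)OCCO2)[C@@H](C(=O)N(C)OC)CC1
F4 | step 12 | N-[(1R,4R,4aR,8aS)-4-[(2R)-4-[(2S)-3,3-dimethyloxiran-2-yl]-2-hydroxybutan-2-yl]-1,6-dimethyl-1,2,3,4,4a,7,8,8a-octahydronaphthalen-1-yl]formamide | CC1=C[C@H]2[C@H]([C@](C)(O)CC[C@@H]3OC3(C)C)CC[C@@](C)(NC=O)[C@H]2CC1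
F5 | step 12 | N-[(1R,4R,4aR,8aS)-4-[(2R,5R)-5-(2-hydroxypropan-2-yl)-2-methyloxolan-2-yl]-1,6-dimethyl-1,2,3,4,4a,7,8,8a-octahydronaphthalen-1-yl]formamide | CC1=C[C@H]2[C@H]([C@@]3(C)CC[C@H](C(C)(C)O)O3)CC[C@@](C)(NC=O)[C@H]2CC1
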